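**Retrosynthetic overview**
- Feature: each outer six-membered ring is an acylphloroglucinol that is non-aromatic at only one atom. This is the sp3 C(CH3)2 carbon, which sits between two enolic C–OH carbons and para to the ring C=O. Removing the four methyl groups in thought gives a flat tris-arene.
- Last disconnection: the four C–CH3 bonds (two per outer ring) lead back to the all-aromatic nonaphenol trimer and four MeI.
- The trimer comes from its nonamethyl ether. The two Ar–CH2 bonds of that ether are made by two successive Friedel–Crafts benzylations of 2,4,6-trimethoxybutyrophenone, with the chloromethylated acetyl arene and then the propionyl arene.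
- During assembly, the outer-ring carbon that is methylated later carries Br. Without it, the free C–H of an attached outer ring and that of the central ring would be electronically alike, and the chlorides could self-condense. Br is removed by hydrogenolysis before deprotection.
- No ring is formed, since all three carbocycles are bought as arenes. The order is: acylate, block and chloromethylate the outer rings, attach the acetyl ring, attach the propionyl ring, unmask, and dearomatise both outer rings last.

Key step: step 11

Remark: the target has no stereocentre and is achiral, so no enantiomer has to be selected. It is one of several interconverting enol tautomers, and the tautomer of the given SMILES is used throughout.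

Step 1
Reactants: 1 1,3,5-trimethoxybenzene; 2 butyryl chloride
Product: 3 1-(2,4,6-trimethoxyphenyl)butan-1-one
Conditions: Bi(OTf)3 (5 mol %), ClCH2CH2Cl, 60 °C
Reagents that add atoms: butyryl chloride (2), CCCC(Cl)=O
Why: Friedel–Crafts acylation under metal-triflate catalysis; the threefold-activated arene reacts once because the new ketone deactivates the ring, and the absence of stoichiometric AlCl3 leaves the ortho methyl ethers intact.

Step 2
Reactants: 1 1,3,5-trimethoxybenzene; 4 propionyl chloride
Product: 5 1-(2,4,6-trimethoxyphenyl)propan-1-one
Conditions: Bi(OTf)3 (5 mol %), ClCH2CH2Cl, 60 °C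
Reagents that add atoms: propionyl chloride (4), CCC(Cl)=O
Why: The same catalytic Friedel–Crafts acylation as in step 1, self-limiting at the mono-ketone.

Step 3
Reactants: 6 2,4,6-trimethoxyacetophenone
Product: 7 1-(3-bromo-2,4,6-trimethoxyphenyl)ethan-1-one
Conditions: NBS (1.0 equiv), MeCN, 0 °C → rt, dark
Reagents that add atoms: N-bromosuccinimide, O=C1CCC(=O)N1Br
Why: Electrophilic aromatic bromination; the two equivalent ring C–H positions are far more nucleophilic than the ketone enol, one equivalent of NBS should stop at the monobromide, and the bromine holds the carbon that later takes the two methyl groups.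

Step 4
Reactants: 5 1-(2,4,6-trimethoxyphenyl)propan-1-one
Product: 8 1-(3-bromo-2,4,6-trimethoxyphenyl)propan-1-one
Conditions: NBS (1.0 equiv), MeCN, 0 °C → rt, dark
Reagents that add atoms: N-bromosuccinimide, O=C1CCC(=O)N1Br
Why: The same electrophilic aromatic monobromination as in step 3.

Step 5
Reactants: 7 1-(3-bromo-2,4,6-trimethoxyphenyl)ethan-1-one
Product: 9 1-[3-bromo-5-(chloromethyl)-2,4,6-trimethoxyphenyl]ethan-1-one
Conditions: (CH2O)n (3 equiv), HCl (g, sat.), ZnCl2 (0.2 equiv), 1,4-dioxane, 0 → 40 °C; cold, short work-up
Reagents that add atoms: formaldehyde (as paraformaldehyde), C=O; hydrogen chloride, Cl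
Why: Blanc chloromethylation; the only remaining aromatic C–H is ortho/para to all three methoxy groups and meta to both deactivating groups, and the excess of formaldehyde and HCl keeps the chloride from being consumed by unreacted 7.

Step 6
Reactants: 8 1-(3-bromo-2,4,6-trimethoxyphenyl)propan-1-one
Product: 10 1-[3-bromo-5-(chloromethyl)-2,4,6-trimethoxyphenyl]propan-1-one
Conditions: (CH2O)n (3 equiv), HCl (g, sat.), ZnCl2 (0.2 equiv), 1,4-dioxane, 0 → 40 °C; cold, short work-up
Reagents that add atoms: formaldehyde (as paraformaldehyde), C=O; hydrogen chloride, Cl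
Why: The same Blanc chloromethylation at the single free ring position as in step 5.

Step 7
Reactants: 3 1-(2,4,6-trimethoxyphenyl)butan-1-one (2.5 equiv, excess recovered); 9 1-[3-bromo-5-(chloromethyl)-2,4,6-trimethoxyphenyl]ethan-1-one
Product: 11 1-{3-[(3-acetyl-5-bromo-2,4,6-trimethoxyphenyl)methyl]-2,4,6-trimethoxyphenyl}butan-1-one
Conditions: ZnCl2 (0.3 equiv), CH2Cl2, slow addition of 9, 0 °C → rt
Reagents that add atoms: none
Why: Friedel–Crafts benzylation; ZnCl2 ionises the methoxy-stabilised benzylic chloride, which has no aromatic C–H and so cannot self-condense, and the excess of 3 (two equivalent free positions) favours the mono-benzylated product.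

Step 8
Reactants: 11 the acetyl/butyryl dimer; 10 1-[3-bromo-5-(chloromethyl)-2,4,6-trimethoxyphenyl]propan-1-one (1.2 equiv)
Product: 12 1-{3-[(3-acetyl-5-bromo-2,4,6-trimethoxyphenyl)methyl]-5-[(3-bromo-2,4,6-trimethoxy-5-propanoylphenyl)methyl]-2,4,6-trimethoxyphenyl}butan-1-one
Conditions: ZnCl2 (0.3 equiv), CH2Cl2, 0 °C → rt
Reagents that add atoms: none
Why: Second Friedel–Crafts benzylation; because bromine blocks the acetyl ring, H-5 of the central ring is the only aromatic C–H in 11, so the substrate itself fixes where the second bridge forms.

Step 9
Reactants: 12 the dibromo trimer nonamethyl ether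
Product: 13 1-{3-[(3-acetyl-2,4,6-trimethoxyphenyl)methyl]-2,4,6-trimethoxy-5-[(2,4,6-trimethoxy-3-propanoylphenyl)methyl]phenyl}butan-1-one
Conditions: H2 (1 atm), 10 % Pd/C, NaOAc (3 equiv), MeOH–EtOAc, rt
Reagents that add atoms: none
Why: Catalytic hydrogenolysis of aryl C–Br bonds; these are cleaved much faster than the twisted, di-ortho-substituted aryl ketones are reduced, and acetate takes up the HBr so that the bridges see no acid.

Step 10
Reactants: 13 the trimer nonamethyl ether
Product: 14 1-{3-[(3-acetyl-2,4,6-trihydroxyphenyl)methyl]-2,4,6-trihydroxy-5-[(2,4,6-trihydroxy-3-propanoylphenyl)methyl]phenyl}butan-1-one (all-aromatic trimer)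
Conditions: BBr3 (15 equiv), CH2Cl2, −78 °C → rt; ice-water, 0 °C
Reagents that add atoms: none
Why: Lewis-acid aryl methyl ether cleavage; BBr3 complexes every OMe and C=O (hence the excess), bromide removes each methyl by SN2, and the phenols stay masked as borates until the cold quench, which limits acid damage to the bridges.

Step 11
Reactants: 14 the all-aromatic nonaphenol trimer; 15 iodomethane (4.0 equiv)
Product: 17 filixic acid ABP (target), via bis(C-methyl) tris-arene 16 (not isolated)
Conditions: NaOMe (8 equiv), MeI (4.0 equiv, slow addition), degassed MeOH, Ar, 0 °C → rt; cold 1 M HCl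
Reagents that add atoms: iodomethane (15), CI
Why: In methanolic methoxide all three rings are polyphenoxides, and in each outer ring the one carbon that still bears hydrogen (flanked by two C–O− carbons, para to the third) attacks MeI by SN2, loses its proton and rearomatises to the C-methyl arene 16; a second SN2 at the same carbon makes it quaternary, so the ring cannot rearomatise and is fixed as the enolised gem-dimethyl cyclohexadienone of 17. The closest known reaction is the NaOMe/MeI nuclear gem-dimethylation of monomeric acylphloroglucinols (3-alkyl-substituted ones included) to acylfilicinic acids, used here on two rings of one molecule; four C–CH3 bonds are formed, no ring is closed and no stereocentre is created. Site selectivity is needed between this carbon, the bridge- and acyl-bearing carbons of the same ring and the fully substituted central ring, and it rests on sterics: a methyl-bearing carbon is far more open than one carrying a CH2Ar or acyl group, and the central ring offers only such congested carbons. C- over O-methylation is favoured by the hydrogen-bonding solvent, which shields the oxygens, and by the soft electrophile. Over-methylation is held back because each dearomatised ring is a strongly acidic β-triketone whose delocalised anion is a much poorer nucleophile than the aromatic polyphenoxides still present, and because only four equivalents of MeI are offered with almost no free methoxide left to waste them. Base-induced exchange of the methylene bridges (retro-Michael loss of a ring via a quinone methide) is slowed by working at or below room temperature under argon and quenching into cold acid.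

**Compound list**
1 | 1,3,5-trimethoxybenzene | COc1cc(OC)cc(OC)c1 | starting material
2 | butyryl chloride | CCCC(Cl)=O | starting material
3 | 1-(2,4,6-trimethoxyphenyl)butan-1-one | CCCC(=O)c1c(OC)cc(OC)cc1OC | intermediate
4 | propionyl chloride | CCC(Cl)=O | starting material
5 | 1-(2,4,6-trimethoxyphenyl)propan-1-one | CCC(=O)c1c(OC)cc(OC)cc1OC | intermediate
6 | 2,4,6-trimethoxyacetophenone | CC(=O)c1c(OC)cc(OC)cc1OC | starting material
7 | 1-(3-bromo-2,4,6-trimethoxyphenyl)ethan-1-one | CC(=O)c1c(OC)cc(OC)c(Br)c1OC | intermediate
8 | 1-(3-bromo-2,4,6-trimethoxyphenyl)propan-1-one | CCC(=O)c1c(OC)cc(OC)c(Br)c1OC | intermediate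
9 | 1-[3-bromo-5-(chloromethyl)-2,4,6-trimethoxyphenyl]ethan-1-one | CC(=O)c1c(OC)c(Br)c(OC)c(CCl)c1OC | intermediate
10 | 1-[3-bromo-5-(chloromethyl)-2,4,6-trimethoxyphenyl]propan-1-one | CCC(=O)c1c(OC)c(Br)c(OC)c(CCl)c1OC | intermediate
11 | 1-{3-[(3-acetyl-5-bromo-2,4,6-trimethoxyphenyl)methyl]-2,4,6-trimethoxyphenyl}butan-1-one | CCCC(=O)c1c(OC)cc(OC)c(Cc2c(OC)c(Br)c(OC)c(C(C)=O)c2OC)c1OC | intermediate
12 | dibromo trimer nonamethyl ether (name as in step 8) | CCCC(=O)c1c(OC)c(Cc2c(OC)c(Br)c(OC)c(C(C)=O)c2OC)c(OC)c(Cc2c(OC)c(Br)c(OC)c(C(=O)CC)c2OC)c1OC | intermediate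
13 | trimer nonamethyl ether (name as in step 9) | CCCC(=O)c1c(OC)c(Cc2c(OC)cc(OC)c(C(C)=O)c2OC)c(OC)c(Cc2c(OC)cc(OC)c(C(=O)CC)c2OC)c1OC | intermediate
14 | all-aromatic nonaphenol trimer (name as in step 10) | CCCC(=O)c1c(O)c(Cc2c(O)cc(O)c(C(C)=O)c2O)c(O)c(Cc2c(O)cc(O)c(C(=O)CC)c2O)c1O | intermediate
15 | iodomethane | CI | starting material
16 | 1-{3-[(3-acetyl-2,4,6-trihydroxy-5-methylphenyl)methyl]-2,4,6-trihydroxy-5-[(2,4,6-trihydroxy-3-methyl-5-propanoylphenyl)methyl]phenyl}butan-1-one | CCCC(=O)c1c(O)c(Cc2c(O)c(C)c(O)c(C(C)=O)c2O)c(O)c(Cc2c(O)c(C)c(O)c(C(=O)CC)c2O)c1O | intermediate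
17 | filixic acid ABP: 2,4,6-trihydroxybutyrophenone carrying at C-3 a CH2–(5-acetyl-2,4-dihydroxy-3,3-dimethyl-6-oxocyclohexa-1,4-dien-1-yl) group and at C-5 a CH2–(2,4-dihydroxy-3,3-dimethyl-6-oxo-5-propanoylcyclohexa-1,4-dien-1-yl) group; achiral | CCCC(=O)c1c(O)c(CC2=C(O)C(C)(C)C(O)=C(C(C)=O)C2=O)c(O)c(CC2=C(O)C(C)(C)C(O)=C(C(=O)CC)C2=O)c1O | target

**Step count**
- Total step count: 11.
- Longest linear sequence: 7 steps (6 → 7 → 9 → 11 → 12 → 13 → 14 → 17). The line 1 → 5 → 8 → 10 → 12 → 13 → 14 → 17 is equally long.

**Steps most likely to fail**

1. Step 11.
   - Risk: the four alkylation events may spread over the many nucleophilic sites. This covers under- and over-methylation, O-methylation and attack at a bridge-bearing carbon. The base may also set off exchange of the methylene bridges.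
   - Fallback: it sets out from dibromide 12 and uses the two bromines as handles. A twofold Suzuki–Miyaura methylation (trimethylboroxine, Pd(OAc)2/SPhos, K3PO4, dioxane–H2O, 100 °C) should give the bis(C-methyl) trimer nonamethyl ether F1. BBr3 cleavage as in step 10 should then deliver 16, now as an isolated compound, where the fallback comes back to the route.
   - From 16, only one dearomatising methylation per outer ring (MeI 2 equiv, NaOMe, MeOH, 0 °C) is left to reach 17. This halves the number of events that must be controlled under basic conditions.

2. Step 10.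
   - Risk: ether cleavage may stay incomplete. Acid-induced heterolysis of an Ar–CH2 bond may be followed by re-alkylation at the free outer-ring positions. Neighbouring phenols may also cyclodehydrate across a bridge.
   - Fallback: it sets out from 12 and removes the methyl groups while the blocking bromines are still in place. No outer-ring carbon can then capture a stray benzylic cation, and the outer rings are less basic towards ipso protonation.
   - BBr3 (CH2Cl2, −78 °C → rt) should give the dibromo nonaphenol trimer F2. Hydrogenolysis (H2, Pd/C, NaOAc, MeOH, rt) should then remove both bromines and come back to the route at 14.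

3. Step 8.
   - Risk: the crowded last C–H of the central ring may capture the benzylic cation slowly. This leaves time for acid-catalysed transfer of the bridge already installed.
   - Fallback: it sets out from 11 and reverses the polarity of the coupling. Blanc chloromethylation at the single free position, with a small electrophile, should give the chloromethylated dimer F3.
   - ZnCl2-catalysed benzylation of an excess (about 4 equiv) of the unbrominated, less hindered ketone 5 should give the monobromo trimer nonamethyl ether F4. Hydrogenolysis as in step 9 comes back to the route at 13.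

**Further compounds**
F1 | step 11 | bis(C-methyl) trimer nonamethyl ether | CCCC(=O)c1c(OC)c(Cc2c(OC)c(C)c(OC)c(C(C)=O)c2OC)c(OC)c(Cc2c(OC)c(C)c(OC)c(C(=O)CC)c2OC)c1OC
F2 | step 10 | dibromo nonaphenol trimer | CCCC(=O)c1c(O)c(Cc2c(O)c(Br)c(O)c(C(C)=O)c2O)c(O)c(Cc2c(O)c(Br)c(O)c(C(=O)CC)c2O)c1O
F3 | step 8 | chloromethylated dimer | CCCC(=O)c1c(OC)c(CCl)c(OC)c(Cc2c(OC)c(Br)c(OC)c(C(C)=O)c2OC)c1OC
F4 | step 8 | monobromo trimer nonamethyl ether | CCCC(=O)c1c(OC)c(Cc2c(OC)c(Br)c(OC)c(C(C)=O)c2OC)c(OC)c(Cc2c(OC)cc(OC)c(C(=O)CC)c2OC)c1OC
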